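**Retrosynthetic overview**
1. Target ⇐ its hydroquinone bis(methyl ether): oxidative demethylation to the quinone, dithionite reduction, acetate put on just before. No ring is formed; the benzene ring is bought.
2. C13–C14: the β,γ-unsaturated ketone ⇐ a chloromethyl ketone (electrophilic α-carbon) + an isobutenylboronate; the chloromethyl ketone ⇐ methyl ester + LiCH2Cl.
3. Key disconnection C5–C6: a lithiated carbamate (α-oxy carbanion, the carbinol carbon used with reversed polarity) + an alkenylboronate; 1,2-metallate shift and oxidation set C5.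
4. Alkenylboronate ⇐ methyl (S)-lactate triflate (electrophilic α-carbon, inversion sets C11) + a silylpentynyl Grignard reagent, then carboalumination–borylation (6E alkene).
5. Carbamate ⇐ a 2,5-dimethoxy-3-methylbenzyl chloride + but-3-yn-1-ol by carboalumination–benzylation (2E alkene).

Assumption: the side chain is numbered C1 (benzylic CH2) to C16, which makes the target (2E,5S,6E,11S).

**Route**

Step 1
Reactants: 1 4-methoxy-2-methylphenol
Product: 2 2-(hydroxymethyl)-4-methoxy-6-methylphenol
Conditions: aq. HCHO (37%), NaOH (1.1 equiv), H2O, N2, 20 °C; AcOH to pH 6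
Reagents that add atoms: formaldehyde, C=O
Why: Lederer–Manasse hydroxymethylation; the phenoxide has only one free ortho position and the para position carries OMe, so formaldehyde enters at C6 only.

Step 2
Reactants: 2 2-(hydroxymethyl)-4-methoxy-6-methylphenol
Product: 3 (2,5-dimethoxy-3-methylphenyl)methanol
Conditions: MeI, K2CO3, acetone, 56 °C
Reagents that add atoms: iodomethane, CI
Why: Williamson ether synthesis; carbonate deprotonates only the phenol, so the benzylic alcohol stays free.

Step 3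
Reactants: 3 (2,5-dimethoxy-3-methylphenyl)methanol
Product: 4 1-(chloromethyl)-2,5-dimethoxy-3-methylbenzene
Conditions: SOCl2, CH2Cl2, 0 °C
Reagents that add atoms: thionyl chloride, O=S(Cl)Cl
Why: Deoxychlorination of an electron-rich benzylic alcohol through its chlorosulfite; the aryl ethers are untouched at 0 °C.

Step 4
Reactants: 5 but-3-yn-1-ol; 4 1-(chloromethyl)-2,5-dimethoxy-3-methylbenzene
Product: 7 (E)-5-(2,5-dimethoxy-3-methylphenyl)-3-methylpent-3-en-1-ol, via alkenylalane 6 (not isolated)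
Conditions: Me3Al (3 equiv), Cp2ZrCl2 (0.25 equiv), CH2Cl2, 0 to 20 °C; excess Me3Al removed in vacuo; 4, Pd(PPh3)4 (5 mol%), THF, 20 °C; aq. work-up
Reagents that add atoms: trimethylaluminium, C[Al](C)C
Why: Negishi zirconium-catalysed carboalumination adds Me and Al syn with Al on the terminal carbon, and the palladium-catalysed cross-coupling of the alkenylalane with the benzylic chloride keeps that geometry, so the 2E alkene forms as one isomer.

Step 5
Reactants: 7 (E)-5-(2,5-dimethoxy-3-methylphenyl)-3-methylpent-3-en-1-ol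
Product: 8 (E)-5-(2,5-dimethoxy-3-methylphenyl)-3-methylpent-3-en-1-yl N,N-diisopropylcarbamate
Conditions: i-Pr2NCOCl, Et3N, CH2Cl2, 40 °C
Reagents that add atoms: N,N-diisopropylcarbamoyl chloride, CC(C)N(C(C)C)C(Cl)=O
Why: Carbamoylation of the primary alcohol gives the Hoppe carbamate that later directs α-lithiation and serves as the leaving group.

Step 6
Reactants: 9 methyl (2S)-2-hydroxypropanoate (methyl (S)-lactate)
Product: 10 methyl (2S)-2-{[(trifluoromethyl)sulfonyl]oxy}propanoate
Conditions: Tf2O, 2,6-lutidine, CH2Cl2, −78 to 0 °C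
Reagents that add atoms: trifluoromethanesulfonic anhydride, O=S(=O)(OS(=O)(=O)C(F)(F)F)C(F)(F)F
Why: O-Sulfonylation with a hindered base leaves the stereocentre untouched and turns the α-carbon of the ester into a strong electrophile.

Step 7
Reactants: 11 (5-chloropent-1-yn-1-yl)trimethylsilane; 10 methyl (2S)-2-{[(trifluoromethyl)sulfonyl]oxy}propanoate
Product: 14 methyl (2S)-2-methylhept-6-ynoate, via Grignard reagent 12 (not isolated), via silylalkyne ester 13 (not isolated)
Conditions: Mg, THF, 66 °C; added slowly to 10, ZnCl2 (5 mol%), THF, 0 °C; aq. wash; crude in MeOH, K2CO3 (0.2 equiv), 20 °C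
Reagents that add atoms: none
Why: Zinc-catalysed SN2 coupling of an α-triflyloxy ester with a Grignard reagent (a triorganozincate is the nucleophile) goes with clean inversion, so (S)-lactate gives the (S)-2-methyl ester that becomes C11; catalytic carbonate in methanol then cleaves the alkynylsilane.

Step 8
Reactants: 14 methyl (2S)-2-methylhept-6-ynoate
Product: 16 methyl (2S,6E)-2,6-dimethyl-7-(4,4,5,5-tetramethyl-1,3,2-dioxaborolan-2-yl)hept-6-enoate, via alkenylalane 15 (not isolated)
Conditions: Me3Al (3 equiv), Cp2ZrCl2 (0.2 equiv), H2O (1 equiv), CH2Cl2, −23 °C; i-PrOBpin (4 equiv), −23 to 20 °C; aq. work-up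
Reagents that add atoms: trimethylaluminium, C[Al](C)C; 2-isopropoxy-4,4,5,5-tetramethyl-1,3,2-dioxaborolane, CC(C)OB1OC(C)(C)C(C)(C)O1
Why: Water-accelerated Negishi carboalumination (syn, Al terminal) followed by aluminium-to-boron transmetalation gives the E-alkenylboronate; at −23 °C the ester is expected to be only complexed by Me3Al and C2 is not enolised.

Step 9 (key step)
Reactants: 8 (E)-5-(2,5-dimethoxy-3-methylphenyl)-3-methylpent-3-en-1-yl N,N-diisopropylcarbamate; 16 methyl (2S,6E)-2,6-dimethyl-7-(4,4,5,5-tetramethyl-1,3,2-dioxaborolan-2-yl)hept-6-enoate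
Product: 20 methyl (2S,6E,8S,10E)-12-(2,5-dimethoxy-3-methylphenyl)-8-hydroxy-2,6,10-trimethyldodeca-6,10-dienoate, via lithiated carbamate 17 (not isolated), via boronate complex 18 (not isolated), via allylic boronic ester 19 (not isolated)
Conditions: 8 (1.2 equiv), s-BuLi, (+)-sparteine, Et2O, −78 °C, 5 h; 16, −78 °C, 1 h; MgBr2·OEt2, −78 to 35 °C; NaBO3·4H2O, THF/H2O, 20 °C
Reagents that add atoms: sodium perborate tetrahydrate (NaBO3·4H2O), [Na+].[Na+].O[B-]1(O)OO[B-](O)(O)OO1.O.O.O.O.O.O
Why: Hoppe–Aggarwal lithiation–borylation: s-BuLi/(+)-sparteine removes the pro-R hydrogen next to the carbamate oxygen, the configurationally stable α-oxy carbanion adds to boron with retention, the alkenyl group shifts from boron to carbon with inversion as the carbamate leaves, and perborate oxidation with retention gives the (S)-carbinol (target C5) with both alkene geometries intact (about 95:5 er expected).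

Step 10
Reactants: 20 methyl (2S,6E,8S,10E)-12-(2,5-dimethoxy-3-methylphenyl)-8-hydroxy-2,6,10-trimethyldodeca-6,10-dienoate
Product: 21 (3S,7E,9S,11E)-1-chloro-13-(2,5-dimethoxy-3-methylphenyl)-9-hydroxy-3,7,11-trimethyltrideca-7,11-dien-2-one
Conditions: MeLi·LiBr (1.0 equiv), THF, −78 °C; ICH2Cl (3 equiv), then MeLi·LiBr (2.5 equiv), −78 °C; AcOH, −78 °C
Reagents that add atoms: chloroiodomethane, ClCI
Why: Carbenoid homologation of an ester: chloromethyllithium (from ICH2Cl by iodine–lithium exchange) adds once because the tetrahedral lithium hemiketal is stable at −78 °C, and the acidic quench releases the chloromethyl ketone without enolising C3; the alcohol is carried as its lithium alkoxide.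

Step 11
Reactants: 21 (3S,7E,9S,11E)-1-chloro-13-(2,5-dimethoxy-3-methylphenyl)-9-hydroxy-3,7,11-trimethyltrideca-7,11-dien-2-one; 22 4,4,5,5-tetramethyl-2-(2-methylprop-1-en-1-yl)-1,3,2-dioxaborolane
Product: 23 (6S,10E,12S,14E)-16-(2,5-dimethoxy-3-methylphenyl)-12-hydroxy-2,6,10,14-tetramethylhexadeca-2,10,14-trien-5-one
Conditions: Pd(OAc)2 (5 mol%), XPhos (10 mol%), K3PO4, THF/H2O, 20 °C
Reagents that add atoms: none
Why: Proposed new method: Suzuki–Miyaura coupling of an aliphatic chloromethyl ketone with an alkenylboronate; oxidative addition of zerovalent palladium into the activated C–Cl bond gives a palladium enolate, and transmetalation with the boronate and reductive elimination form C13–C14 with the alkene directly in the β,γ-position; the closest known reaction type is the palladium-catalysed Suzuki coupling of chloroacetates and chloroacetamides with alkenylboron reagents (also nickel-catalysed alkenylation of α-bromo ketones), and phosphate at 20 °C is chosen to avoid conjugation of the enone and epimerisation at C6.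

Step 12
Reactants: 23 (6S,10E,12S,14E)-16-(2,5-dimethoxy-3-methylphenyl)-12-hydroxy-2,6,10,14-tetramethylhexadeca-2,10,14-trien-5-one
Product: 24 (2E,5S,6E,11S)-1-(2,5-dimethoxy-3-methylphenyl)-3,7,11,15-tetramethyl-12-oxohexadeca-2,6,14-trien-5-yl acetate
Conditions: Ac2O, pyridine, DMAP (cat.), CH2Cl2, 0 °C
Reagents that add atoms: acetic anhydride, CC(=O)OC(C)=O
Why: DMAP-catalysed acylation of the only free hydroxyl group; weak amine bases at 0 °C do not isomerise the β,γ-unsaturated ketone.

Step 13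
Reactants: 24 (2E,5S,6E,11S)-1-(2,5-dimethoxy-3-methylphenyl)-3,7,11,15-tetramethyl-12-oxohexadeca-2,6,14-trien-5-yl acetate
Product: 26 (2E,5S,6E,11S)-1-(2,5-dihydroxy-3-methylphenyl)-3,7,11,15-tetramethyl-12-oxohexadeca-2,6,14-trien-5-yl acetate, via quinone 25 (not isolated)
Conditions: (NH4)2Ce(NO3)6 (2.5 equiv), MeCN/H2O, 0 °C; Et2O extract shaken with aq. Na2S2O4, 20 °C, argon
Reagents that add atoms: water, O
Why: Oxidative demethylation of the 1,4-dimethoxyarene (single-electron oxidation, water adds ipso, methanol leaves) gives the p-quinone, which dithionite reduces to the hydroquinone; acetate, ketone, trisubstituted alkenes and both stereocentres are not involved.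

**Compound list**
1 | 4-methoxy-2-methylphenol | COc1ccc(O)c(C)c1 | starting material
2 | 2-(hydroxymethyl)-4-methoxy-6-methylphenol | COc1cc(C)c(O)c(CO)c1 | intermediate
3 | (2,5-dimethoxy-3-methylphenyl)methanol | COc1cc(C)c(OC)c(CO)c1 | intermediate
4 | 1-(chloromethyl)-2,5-dimethoxy-3-methylbenzene | COc1cc(C)c(OC)c(CCl)c1 | intermediate
5 | but-3-yn-1-ol | C#CCCO | starting material
6 | (E)-[4-(dimethylalumanyloxy)-2-methylbut-1-en-1-yl]dimethylalumane | C[Al](C)/C=C(\C)CCO[Al](C)C | intermediate
7 | (E)-5-(2,5-dimethoxy-3-methylphenyl)-3-methylpent-3-en-1-ol | OCC/C(C)=C/Cc1cc(OC)cc(C)c1OC | intermediate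
8 | (E)-5-(2,5-dimethoxy-3-methylphenyl)-3-methylpent-3-en-1-yl N,N-diisopropylcarbamate | CC(C)N(C(C)C)C(=O)OCC/C(C)=C/Cc1cc(OC)cc(C)c1OC | intermediate
9 | methyl (2S)-2-hydroxypropanoate | C[C@H](O)C(=O)OC | starting material
10 | methyl (2S)-2-{[(trifluoromethyl)sulfonyl]oxy}propanoate | C[C@H](OS(=O)(=O)C(F)(F)F)C(=O)OC | intermediate
11 | (5-chloropent-1-yn-1-yl)trimethylsilane | C[Si](C)(C)C#CCCCCl | starting material
12 | [5-(trimethylsilyl)pent-4-yn-1-yl]magnesium chloride | C[Si](C)(C)C#CCCC[Mg]Cl | intermediate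
13 | methyl (2S)-2-methyl-7-(trimethylsilyl)hept-6-ynoate | C[Si](C)(C)C#CCCC[C@H](C)C(=O)OC | intermediate
14 | methyl (2S)-2-methylhept-6-ynoate | C#CCCC[C@H](C)C(=O)OC | intermediate
15 | methyl (2S,6E)-7-(dimethylalumanyl)-2,6-dimethylhept-6-enoate | C[Al](C)/C=C(\C)CCC[C@H](C)C(=O)OC | intermediate
16 | methyl (2S,6E)-2,6-dimethyl-7-(4,4,5,5-tetramethyl-1,3,2-dioxaborolan-2-yl)hept-6-enoate | CC1(C)OB(/C=C(\C)CCC[C@H](C)C(=O)OC)OC1(C)C | intermediate
17 | (1R,3E)-5-(2,5-dimethoxy-3-methylphenyl)-1-lithio-3-methylpent-3-en-1-yl N,N-diisopropylcarbamate (sparteine complex) | CC(C)N(C(C)C)C(=O)O[C@H]([Li])C/C(C)=C/Cc1cc(OC)cc(C)c1OC | intermediate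
18 | lithium [(1R,3E)-1-(diisopropylcarbamoyloxy)-5-(2,5-dimethoxy-3-methylphenyl)-3-methylpent-3-en-1-yl][(1E,6S)-7-methoxy-2,6-dimethyl-7-oxohept-1-en-1-yl](2,3-dimethylbutane-2,3-diolato)borate | [Li+].CC(C)N(C(C)C)C(=O)O[C@H]([B-]1(/C=C(\C)CCC[C@H](C)C(=O)OC)OC(C)(C)C(C)(C)O1)C/C(C)=C/Cc1cc(OC)cc(C)c1OC | intermediate
19 | methyl (2S,6E,8S,10E)-12-(2,5-dimethoxy-3-methylphenyl)-2,6,10-trimethyl-8-(4,4,5,5-tetramethyl-1,3,2-dioxaborolan-2-yl)dodeca-6,10-dienoate | CC1(C)OB(OC1(C)C)[C@H](/C=C(\C)CCC[C@H](C)C(=O)OC)C/C(C)=C/Cc1cc(OC)cc(C)c1OC | intermediate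
20 | methyl (2S,6E,8S,10E)-12-(2,5-dimethoxy-3-methylphenyl)-8-hydroxy-2,6,10-trimethyldodeca-6,10-dienoate | O[C@H](/C=C(\C)CCC[C@H](C)C(=O)OC)C/C(C)=C/Cc1cc(OC)cc(C)c1OC | intermediate
21 | (3S,7E,9S,11E)-1-chloro-13-(2,5-dimethoxy-3-methylphenyl)-9-hydroxy-3,7,11-trimethyltrideca-7,11-dien-2-one | O[C@H](/C=C(\C)CCC[C@H](C)C(=O)CCl)C/C(C)=C/Cc1cc(OC)cc(C)c1OC | intermediate
22 | 4,4,5,5-tetramethyl-2-(2-methylprop-1-en-1-yl)-1,3,2-dioxaborolane | CC(C)=CB1OC(C)(C)C(C)(C)O1 | starting material
23 | (6S,10E,12S,14E)-16-(2,5-dimethoxy-3-methylphenyl)-12-hydroxy-2,6,10,14-tetramethylhexadeca-2,10,14-trien-5-one | O[C@H](/C=C(\C)CCC[C@H](C)C(=O)CC=C(C)C)C/C(C)=C/Cc1cc(OC)cc(C)c1OC | intermediate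
24 | (2E,5S,6E,11S)-1-(2,5-dimethoxy-3-methylphenyl)-3,7,11,15-tetramethyl-12-oxohexadeca-2,6,14-trien-5-yl acetate | CC(=O)O[C@H](/C=C(\C)CCC[C@H](C)C(=O)CC=C(C)C)C/C(C)=C/Cc1cc(OC)cc(C)c1OC | intermediate
25 | (2E,5S,6E,11S)-3,7,11,15-tetramethyl-1-(5-methyl-3,6-dioxocyclohexa-1,4-dien-1-yl)-12-oxohexadeca-2,6,14-trien-5-yl acetate | CC(=O)O[C@H](/C=C(\C)CCC[C@H](C)C(=O)CC=C(C)C)C/C(C)=C/CC1=CC(=O)C=C(C)C1=O | intermediate
26 | (2E,5S,6E,11S)-1-(2,5-dihydroxy-3-methylphenyl)-3,7,11,15-tetramethyl-12-oxohexadeca-2,6,14-trien-5-yl acetate | CC(=O)O[C@H](/C=C(\C)CCC[C@H](C)C(=O)CC=C(C)C)C/C(C)=C/Cc1cc(O)cc(C)c1O | target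

**Totals and risks**

Total step count: 13. Longest linear sequence: 10 steps (steps 1, 2, 3, 4, 5, 9, 10, 11, 12, 13).

The three steps most likely to fail:

Step 9 (lithiation–borylation). s-BuLi may also deprotonate the benzylic–allylic CH2 or the dimethoxyarene ring of 8, and the lithiated carbamate may attack the ester of 16. Fallback: make the C5–C6 bond with normal polarity by an asymmetric Nozaki–Hiyama–Kishi coupling, setting out from 7 and 14 and coming back at 20. Alcohol 7 is oxidised with Dess–Martin periodinane to (E)-5-(2,5-dimethoxy-3-methylphenyl)-3-methylpent-3-enal F1, which is used at once because it conjugates easily. Alkyne 14 is carboaluminated as in step 8 (via 15) but quenched with I2 to give methyl (2S,6E)-7-iodo-2,6-dimethylhept-6-enoate F2. F1 and F2 are then joined with CrCl2, catalytic NiCl2 and a chiral sulfonamide ligand chosen for the (S)-alcohol, which is 20.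

Step 11 (coupling of the chloromethyl ketone). Protodehalogenation of the palladium enolate, or base-induced shift of the new alkene into conjugation, may dominate. Fallback: acylate a sulfone-stabilised prenyl anion, setting out from 20 (so step 10 is bypassed too) and coming back at 23. Ester 20 is treated with excess [(3-methylbut-2-en-1-yl)sulfonyl]benzene deprotonated by n-BuLi (THF, −78 to 0 °C) to give (6S,10E,12S,14E)-16-(2,5-dimethoxy-3-methylphenyl)-12-hydroxy-2,6,10,14-tetramethyl-4-(phenylsulfonyl)hexadeca-2,10,14-trien-5-one F3 as a mixture of C4 epimers. Reductive desulfonylation with SmI2 in THF/MeOH at −78 °C, with kinetic α-protonation of the dienolate, gives 23.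

Step 8 (carboalumination beside a methyl ester). Me3Al may alkylate or epimerise the ester before the alkyne reacts. Fallback: build the same alkenylboronate without aluminium by copper-catalysed syn-methylboration, in which boron is placed first and the methyl group second. It sets out from 14 and comes back at 16: 14 with B2pin2, MeI, CuCl (10 mol%), Xantphos and LiOt-Bu in THF at 0 to 20 °C gives 16 directly, so this path has no new compound (F0).

Further compounds
F1 | step 9 | (E)-5-(2,5-dimethoxy-3-methylphenyl)-3-methylpent-3-enal | O=CC/C(C)=C/Cc1cc(OC)cc(C)c1OC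
F2 | step 9 | methyl (2S,6E)-7-iodo-2,6-dimethylhept-6-enoate | I/C=C(\C)CCC[C@H](C)C(=O)OC
F3 | step 11 | (6S,10E,12S,14E)-16-(2,5-dimethoxy-3-methylphenyl)-12-hydroxy-2,6,10,14-tetramethyl-4-(phenylsulfonyl)hexadeca-2,10,14-trien-5-one | O[C@H](/C=C(\C)CCC[C@H](C)C(=O)C(C=C(C)C)S(=O)(=O)c1ccccc1)C/C(C)=C/Cc1cc(OC)cc(C)c1OC
F0 | step 8 | none | none
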